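**Strategy.** The cyclohexane core (iridal numbering: C6 bears the hydroxypropyl chain, C7 the alkylidene, C8 and C9 are the ring CH2 groups, C10 the carbinol, C11 the quaternary carbon) is disconnected at C6–C7 and C8–C9. A catalytic enantioselective Diels–Alder reaction of a 2-silyloxydiene (C9=C10–C11=C6) with but-3-yn-2-one (C7≡C8) closes this ring in one operation, exploiting the 1,4-relation between oxygenated C10 and the acyl-derived alkylidene carbon C7. It sets C6 and leaves a C10=C11 silyl enol ether (for C11 allylation and C10 methylation) and a C7=C8 enone (for the Z-alkylidene). The side chain is added by Wittig and alkenylzinc steps.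

Key step: step 3

Assumption: the usual sense of induction is taken for the oxazaborolidinium catalyst (step 3) and for (+)-MIB (step 13), and the enantiomeric catalyst is used if either is reversed; locants in the text follow iridal numbering (C1 = formyl carbon, C6–C11 = ring, C16 = acetoxy carbon). TBS = tert-butyldimethylsilyl, TES = triethylsilyl.

**Step 1**
Reactants: 1 4-[(tert-butyldimethylsilyl)oxy]butanal; 2 3-(triphenyl-λ5-phosphanylidene)butan-2-one
Product: 3 (E)-7-[(tert-butyldimethylsilyl)oxy]-3-methylhept-3-en-2-one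
Conditions: toluene, 90 °C
Reagents that add atoms: none
Why: Wittig olefination with a stabilized α-methyl keto ylide is selective for the aldehyde and should give the E-trisubstituted enone.

**Step 2**
Reactants: 3 (E)-7-[(tert-butyldimethylsilyl)oxy]-3-methylhept-3-en-2-one
Product: 5 (E)-tert-butyldimethyl{[5-methyl-6-(triethylsilyloxy)hepta-4,6-dien-1-yl]oxy}silane, via lithium dienolate 4 (not isolated)
Conditions: LDA (LiN(iPr)2), THF, −78 °C; then TESCl, −78 → 0 °C
Reagents that add atoms: chlorotriethylsilane, CC[Si](Cl)(CC)CC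
Why: Kinetic deprotonation of the enone at the α′-methyl group and O-silylation of the cross-conjugated dienolate (silyl enol ether formation) should give the 2-silyloxydiene with the E-alkene unchanged.

**Step 3**
Reactants: 5 (E)-tert-butyldimethyl{[5-methyl-6-(triethylsilyloxy)hepta-4,6-dien-1-yl]oxy}silane; 6 but-3-yn-2-one
Product: 7 1-[(6S)-6-{3-[(tert-butyldimethylsilyl)oxy]propyl}-5-methyl-4-(triethylsilyloxy)cyclohexa-1,4-dien-1-yl]ethan-1-one
Conditions: (S)-3,3-diphenyl-1-(o-tolyl)tetrahydro-1H,3H-pyrrolo[1,2-c][1,3,2]oxazaborole·Tf2NH (20 mol %), CH2Cl2, −78 → −40 °C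
Reagents that add atoms: none
Why: The oxazaborolidinium ion binds the ketone oxygen of 6 and lowers its LUMO, so diene 5 adds in a concerted, asynchronous normal-demand [4+2] cycloaddition in which the nucleophilic CH2 terminus (C9) of the silyl enol ether bonds to the alkyne CH (C8) slightly ahead of C6 bonding to C7. The closest known reaction type is the chiral-Lewis-acid-catalysed Diels–Alder reaction of alkynyl ketones with 2-silyloxydienes. The cyclohexa-1,4-diene ring is closed by intermolecular cycloaddition, both new bonds being ring bonds formed suprafacially on the s-cis diene. The only new stereocentre, C6, is set by the catalyst, which shields one quadrant of the bound ynone so that the diene presents a single face of its E-configured C6 terminus. The step needs para regioselectivity (siloxy C10 1,4 to acetyl C7), secured by matching the largest HOMO coefficient at C9 with the largest LUMO coefficient at C8 and reinforced by the C6 alkyl group, and enantiofacial selectivity, secured by the catalyst. The alkyne dienophile leaves the C7=C8 enone that later delivers the regiodefined Z-enolate.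

**Step 4**
Reactants: 7 1-[(6S)-6-{3-[(tert-butyldimethylsilyl)oxy]propyl}-5-methyl-4-(triethylsilyloxy)cyclohexa-1,4-dien-1-yl]ethan-1-one
Product: 9 (1Z)-1-[(2S)-2-{3-[(tert-butyldimethylsilyl)oxy]propyl}-3-methyl-4-(triethylsilyloxy)cyclohex-3-en-1-ylidene]ethyl trifluoromethanesulfonate, via lithium enolate 8 (not isolated)
Conditions: Li, NH3(l)/THF, t-BuOH (1 equiv), −78 °C; isoprene; then PhNTf2, THF, −78 → 0 °C
Reagents that add atoms: N-phenylbis(trifluoromethanesulfonimide), O=S(=O)(N(c1ccccc1)S(=O)(=O)C(F)(F)F)C(F)(F)F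
Why: Dissolving-metal (Birch-type) conjugate reduction gives the tetrasubstituted lithium enolate regiospecifically and O-triflation traps it; because the enone reacts through its s-trans conformer (acetyl methyl next to the C8–H, not next to the branched C6), the enolate oxygen should end up cis to C6, which is the Z geometry needed.

**Step 5**
Reactants: 9 (1Z)-1-[(2S)-2-{3-[(tert-butyldimethylsilyl)oxy]propyl}-3-methyl-4-(triethylsilyloxy)cyclohex-3-en-1-ylidene]ethyl trifluoromethanesulfonate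
Product: 10 (2Z)-2-[(2R)-2-{3-[(tert-butyldimethylsilyl)oxy]propyl}-3-methyl-4-(triethylsilyloxy)cyclohex-3-en-1-ylidene]propan-1-ol
Conditions: Bu3SnCH2OH, Pd(PPh3)4 (10 mol %), LiCl, dioxane, 90 °C
Reagents that add atoms: (tributylstannyl)methanol, CCCC[Sn](CCCC)(CCCC)CO
Why: Stille coupling: oxidative addition of the enol triflate to zerovalent palladium, transfer of the hydroxymethyl group from tin and reductive elimination proceed with retention of alkene geometry, so CH2OH replaces the triflate cis to C6.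

**Step 6**
Reactants: 10 (2Z)-2-[(2R)-2-{3-[(tert-butyldimethylsilyl)oxy]propyl}-3-methyl-4-(triethylsilyloxy)cyclohex-3-en-1-ylidene]propan-1-ol
Product: 11 tert-butyl{[(2Z)-2-[(2R)-2-{3-[(tert-butyldimethylsilyl)oxy]propyl}-3-methyl-4-(triethylsilyloxy)cyclohex-3-en-1-ylidene]propyl]oxy}dimethylsilane
Conditions: TBSCl, imidazole, DMF, 25 °C
Reagents that add atoms: tert-butylchlorodimethylsilane, CC(C)(C)[Si](C)(C)Cl
Why: Standard silylation of the primary allylic alcohol; the basic medium leaves the TES enol ether intact.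

**Step 7**
Reactants: 11 tert-butyl{[(2Z)-2-[(2R)-2-{3-[(tert-butyldimethylsilyl)oxy]propyl}-3-methyl-4-(triethylsilyloxy)cyclohex-3-en-1-ylidene]propyl]oxy}dimethylsilane
Product: 12 (2S,3R,4Z)-2-methyl-2-(prop-2-en-1-yl)-3-{3-[(tert-butyldimethylsilyl)oxy]propyl}-4-{1-[(tert-butyldimethylsilyl)oxy]propan-2-ylidene}cyclohexan-1-one
Conditions: allyl methyl carbonate, Pd2(dba)3 (2.5 mol %), dppe, TBAT (Bu4N+ Ph3SiF2−, 1.0 equiv), THF, 25 °C; aq NH4Cl
Reagents that add atoms: allyl methyl carbonate, C=CCOC(=O)OC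
Why: Tsuji allylation of a silyl enol ether: fluoride releases the regiodefined tetrasubstituted enolate, which is C-allylated by the π-allylpalladium complex; the C6 chain is held pseudo-axial by allylic strain against the C11 methyl and the Z-alkylidene, so allyl should enter from the opposite face and give the quaternary C11 with allyl trans to the C6 chain (11S).

**Step 8**
Reactants: 12 (2S,3R,4Z)-2-methyl-2-(prop-2-en-1-yl)-3-{3-[(tert-butyldimethylsilyl)oxy]propyl}-4-{1-[(tert-butyldimethylsilyl)oxy]propan-2-ylidene}cyclohexan-1-one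
Product: 14 triethyl{[(1S,2S,3R,4Z)-1,2-dimethyl-2-(prop-2-en-1-yl)-3-{3-[(tert-butyldimethylsilyl)oxy]propyl}-4-{1-[(tert-butyldimethylsilyl)oxy]propan-2-ylidene}cyclohexyl]oxy}silane, via lithium alkoxide 13 (not isolated)
Conditions: MeLi, Et2O, −78 °C; then TESOTf, −78 → 0 °C
Reagents that add atoms: methyllithium, [Li]C; triethylsilyl trifluoromethanesulfonate, CC[Si](CC)(CC)OS(=O)(=O)C(F)(F)F
Why: 1,2-Addition of MeLi should occur from the face opposite the C6 chain and the C11 methyl (syn-axial or α-axial shielding of the upper face in either chair), giving the 10S carbinol with OH cis to the C11 methyl, and the alkoxide is silylated in the same flask so that no lactol can form at the later aldehyde stage.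

**Step 9**
Reactants: 14 triethyl{[(1S,2S,3R,4Z)-1,2-dimethyl-2-(prop-2-en-1-yl)-3-{3-[(tert-butyldimethylsilyl)oxy]propyl}-4-{1-[(tert-butyldimethylsilyl)oxy]propan-2-ylidene}cyclohexyl]oxy}silane
Product: 16 3-[(1S,2S,5Z,6R)-1,2-dimethyl-2-(triethylsilyloxy)-6-{3-[(tert-butyldimethylsilyl)oxy]propyl}-5-{1-[(tert-butyldimethylsilyl)oxy]propan-2-ylidene}cyclohexyl]propan-1-ol, via B-alkyl-9-borabicyclononane 15 (not isolated)
Conditions: 9-BBN, THF, 0 → 25 °C; then NaOH, H2O2, 0 °C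
Reagents that add atoms: hydrogen peroxide, OO
Why: Brown hydroboration–oxidation: 9-BBN adds only to the terminal alkene with anti-Markovnikov regiochemistry (the tetrasubstituted alkene is inert) and alkaline peroxide gives the primary alcohol.

**Step 10**
Reactants: 16 3-[(1S,2S,5Z,6R)-1,2-dimethyl-2-(triethylsilyloxy)-6-{3-[(tert-butyldimethylsilyl)oxy]propyl}-5-{1-[(tert-butyldimethylsilyl)oxy]propan-2-ylidene}cyclohexyl]propan-1-ol
Product: 17 3-[(1S,2S,5Z,6R)-1,2-dimethyl-2-(triethylsilyloxy)-6-{3-[(tert-butyldimethylsilyl)oxy]propyl}-5-{1-[(tert-butyldimethylsilyl)oxy]propan-2-ylidene}cyclohexyl]propanal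
Conditions: DMP, CH2Cl2, 0 → 25 °C
Reagents that add atoms: none
Why: Dess–Martin oxidation converts the primary alcohol into the aldehyde under near-neutral conditions that the silyl ethers tolerate.

**Step 11**
Reactants: 17 3-[(1S,2S,5Z,6R)-1,2-dimethyl-2-(triethylsilyloxy)-6-{3-[(tert-butyldimethylsilyl)oxy]propyl}-5-{1-[(tert-butyldimethylsilyl)oxy]propan-2-ylidene}cyclohexyl]propanal; 18 2-(triphenyl-λ5-phosphanylidene)propanal
Product: 19 (2E)-2-methyl-5-[(1S,2S,5Z,6R)-1,2-dimethyl-2-(triethylsilyloxy)-6-{3-[(tert-butyldimethylsilyl)oxy]propyl}-5-{1-[(tert-butyldimethylsilyl)oxy]propan-2-ylidene}cyclohexyl]pent-2-enal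
Conditions: toluene, 90 °C
Reagents that add atoms: none
Why: Wittig olefination with the formyl-stabilized ylide reacts only at the aldehyde and should give the E-2-methyl enal.

**Step 12**
Reactants: 20 (S)-citronellal [(3S)-3,7-dimethyloct-6-enal]
Product: 21 (3S)-3,7-dimethyloct-6-en-1-yne
Conditions: C4F9SO2F (NfF), phosphazene base P2-Et, DMF, −20 → 25 °C
Reagents that add atoms: none
Why: One-pot enol nonaflate formation and base-induced β-elimination (aldehyde-to-alkyne conversion via an enol sulfonate) turns CH2–CHO into C≡CH without touching the C19 stereocentre, which is not part of the enolate, and the product is protected as its acetylide from propargylic deprotonation.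

**Step 13**
Reactants: 19 (2E)-2-methyl-5-[(1S,2S,5Z,6R)-1,2-dimethyl-2-(triethylsilyloxy)-6-{3-[(tert-butyldimethylsilyl)oxy]propyl}-5-{1-[(tert-butyldimethylsilyl)oxy]propan-2-ylidene}cyclohexyl]pent-2-enal; 21 (3S)-3,7-dimethyloct-6-en-1-yne
Product: 24 (3E,5R,6E,8S)-1-[(1S,2S,5Z,6R)-1,2-dimethyl-2-(triethylsilyloxy)-6-{3-[(tert-butyldimethylsilyl)oxy]propyl}-5-{1-[(tert-butyldimethylsilyl)oxy]propan-2-ylidene}cyclohexyl]-4,8,12-trimethyltrideca-3,6,11-trien-5-ol, via alkenyldicyclohexylborane 22 (not isolated), via alkenyl(methyl)zinc 23 (not isolated)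
Conditions: 21, Cy2BH, toluene, 0 → 25 °C; Me2Zn, −78 °C; (2R)-3-exo-morpholinoisoborneol [(+)-MIB, 10 mol %]; then 19, −20 → 0 °C; aq NH4Cl
Reagents that add atoms: none
Why: Syn-hydroboration of the terminal alkyne gives the E-alkenylborane, boron-to-zinc transmetalation and amino-alcohol-catalysed 1,2-addition to the enal (Oppolzer-type enantioselective alkenylzinc addition) form C16–C17, the (+)-MIB–zinc complex directing attack to the Re face of the aldehyde to set 16R.

**Step 14**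
Reactants: 24 (3E,5R,6E,8S)-1-[(1S,2S,5Z,6R)-1,2-dimethyl-2-(triethylsilyloxy)-6-{3-[(tert-butyldimethylsilyl)oxy]propyl}-5-{1-[(tert-butyldimethylsilyl)oxy]propan-2-ylidene}cyclohexyl]-4,8,12-trimethyltrideca-3,6,11-trien-5-ol
Product: 25 (3E,5R,6E,8S)-1-[(1S,2S,5Z,6R)-1,2-dimethyl-2-(triethylsilyloxy)-6-{3-[(tert-butyldimethylsilyl)oxy]propyl}-5-{1-[(tert-butyldimethylsilyl)oxy]propan-2-ylidene}cyclohexyl]-4,8,12-trimethyltrideca-3,6,11-trien-5-yl acetate
Conditions: Ac2O, pyridine, DMAP (cat.), CH2Cl2, 0 °C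
Reagents that add atoms: acetic anhydride, CC(=O)OC(C)=O
Why: DMAP-catalysed acylation of the only free hydroxyl group proceeds with retention at C16.

**Step 15**
Reactants: 25 (3E,5R,6E,8S)-1-[(1S,2S,5Z,6R)-1,2-dimethyl-2-(triethylsilyloxy)-6-{3-[(tert-butyldimethylsilyl)oxy]propyl}-5-{1-[(tert-butyldimethylsilyl)oxy]propan-2-ylidene}cyclohexyl]-4,8,12-trimethyltrideca-3,6,11-trien-5-yl acetate
Product: 26 (3E,5R,6E,8S)-1-[(1S,2S,5Z,6R)-2-hydroxy-5-(1-hydroxypropan-2-ylidene)-6-(3-hydroxypropyl)-1,2-dimethylcyclohexyl]-4,8,12-trimethyltrideca-3,6,11-trien-5-yl acetate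
Conditions: HF·pyridine, pyridine, THF, 0 → 25 °C
Reagents that add atoms: none
Why: Fluoride-mediated desilylation under pyridine-buffered conditions should remove both primary TBS ethers and the tertiary TES ether while keeping the acid-sensitive bis-allylic acetate.

**Step 16**
Reactants: 26 (3E,5R,6E,8S)-1-[(1S,2S,5Z,6R)-2-hydroxy-5-(1-hydroxypropan-2-ylidene)-6-(3-hydroxypropyl)-1,2-dimethylcyclohexyl]-4,8,12-trimethyltrideca-3,6,11-trien-5-yl acetate
Product: 27 (2Z)-2-[(2R,3S,4S)-3-[(3E,5R,6E,8S)-5-acetoxy-4,8,12-trimethyltrideca-3,6,11-trien-1-yl]-4-hydroxy-2-(3-hydroxypropyl)-3,4-dimethylcyclohexylidene]propanal (CNP0259235.1)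
Conditions: MnO2, CH2Cl2, 25 °C
Reagents that add atoms: none
Why: MnO2 oxidizes allylic alcohols selectively, so only the C1 hydroxyl should be converted into the aldehyde, with the saturated primary alcohol, the tertiary alcohol, the acetate and the Z geometry left unchanged.

**Compound list**
1 | 4-[(tert-butyldimethylsilyl)oxy]butanal | O=CCCCO[Si](C)(C)C(C)(C)C | starting material
2 | 3-(triphenyl-λ5-phosphanylidene)butan-2-one | CC(=O)C(C)=P(c1ccccc1)(c1ccccc1)c1ccccc1 | starting material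
3 | (E)-7-[(tert-butyldimethylsilyl)oxy]-3-methylhept-3-en-2-one | CC(=O)/C(C)=C/CCCO[Si](C)(C)C(C)(C)C | intermediate
4 | lithium (3E)-7-[(tert-butyldimethylsilyl)oxy]-3-methylhepta-1,3-dien-2-olate | [Li]OC(=C)/C(C)=C/CCCO[Si](C)(C)C(C)(C)C | intermediate
5 | (E)-tert-butyldimethyl{[5-methyl-6-(triethylsilyloxy)hepta-4,6-dien-1-yl]oxy}silane | C=C(O[Si](CC)(CC)CC)/C(C)=C/CCCO[Si](C)(C)C(C)(C)C | intermediate
6 | but-3-yn-2-one | CC(=O)C#C | starting material
7 | 1-[(6S)-6-{3-[(tert-butyldimethylsilyl)oxy]propyl}-5-methyl-4-(triethylsilyloxy)cyclohexa-1,4-dien-1-yl]ethan-1-one | CC1=C(O[Si](CC)(CC)CC)CC=C(C(C)=O)[C@H]1CCCO[Si](C)(C)C(C)(C)C | intermediate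
8 | lithium (1Z)-1-[(2S)-2-{3-[(tert-butyldimethylsilyl)oxy]propyl}-3-methyl-4-(triethylsilyloxy)cyclohex-3-en-1-ylidene]ethan-1-olate | CC1=C(O[Si](CC)(CC)CC)CC/C(=C(\C)O[Li])[C@H]1CCCO[Si](C)(C)C(C)(C)C | intermediate
9 | (1Z)-1-[(2S)-2-{3-[(tert-butyldimethylsilyl)oxy]propyl}-3-methyl-4-(triethylsilyloxy)cyclohex-3-en-1-ylidene]ethyl trifluoromethanesulfonate | CC1=C(O[Si](CC)(CC)CC)CC/C(=C(\C)OS(=O)(=O)C(F)(F)F)[C@H]1CCCO[Si](C)(C)C(C)(C)C | intermediate
10 | (2Z)-2-[(2R)-2-{3-[(tert-butyldimethylsilyl)oxy]propyl}-3-methyl-4-(triethylsilyloxy)cyclohex-3-en-1-ylidene]propan-1-ol | CC1=C(O[Si](CC)(CC)CC)CC/C(=C(\C)CO)[C@H]1CCCO[Si](C)(C)C(C)(C)C | intermediate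
11 | tert-butyl{[(2Z)-2-[(2R)-2-{3-[(tert-butyldimethylsilyl)oxy]propyl}-3-methyl-4-(triethylsilyloxy)cyclohex-3-en-1-ylidene]propyl]oxy}dimethylsilane | CC1=C(O[Si](CC)(CC)CC)CC/C(=C(\C)CO[Si](C)(C)C(C)(C)C)[C@H]1CCCO[Si](C)(C)C(C)(C)C | intermediate
12 | (2S,3R,4Z)-2-methyl-2-(prop-2-en-1-yl)-3-{3-[(tert-butyldimethylsilyl)oxy]propyl}-4-{1-[(tert-butyldimethylsilyl)oxy]propan-2-ylidene}cyclohexan-1-one | C=CC[C@@]1(C)[C@H](CCCO[Si](C)(C)C(C)(C)C)/C(=C(/C)CO[Si](C)(C)C(C)(C)C)CCC1=O | intermediate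
13 | lithium (1S,2S,3R,4Z)-1,2-dimethyl-2-(prop-2-en-1-yl)-3-{3-[(tert-butyldimethylsilyl)oxy]propyl}-4-{1-[(tert-butyldimethylsilyl)oxy]propan-2-ylidene}cyclohexan-1-olate | C=CC[C@@]1(C)[C@H](CCCO[Si](C)(C)C(C)(C)C)/C(=C(/C)CO[Si](C)(C)C(C)(C)C)CC[C@]1(C)O[Li] | intermediate
14 | triethyl{[(1S,2S,3R,4Z)-1,2-dimethyl-2-(prop-2-en-1-yl)-3-{3-[(tert-butyldimethylsilyl)oxy]propyl}-4-{1-[(tert-butyldimethylsilyl)oxy]propan-2-ylidene}cyclohexyl]oxy}silane | C=CC[C@@]1(C)[C@H](CCCO[Si](C)(C)C(C)(C)C)/C(=C(/C)CO[Si](C)(C)C(C)(C)C)CC[C@]1(C)O[Si](CC)(CC)CC | intermediate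
15 | 9-{3-[(1S,2S,5Z,6R)-1,2-dimethyl-2-(triethylsilyloxy)-6-{3-[(tert-butyldimethylsilyl)oxy]propyl}-5-{1-[(tert-butyldimethylsilyl)oxy]propan-2-ylidene}cyclohexyl]propyl}-9-borabicyclo[3.3.1]nonane | C1CC2CCCC(C1)B2CCC[C@@]3(C)[C@H](CCCO[Si](C)(C)C(C)(C)C)/C(=C(/C)CO[Si](C)(C)C(C)(C)C)CC[C@]3(C)O[Si](CC)(CC)CC | intermediate
16 | 3-[(1S,2S,5Z,6R)-1,2-dimethyl-2-(triethylsilyloxy)-6-{3-[(tert-butyldimethylsilyl)oxy]propyl}-5-{1-[(tert-butyldimethylsilyl)oxy]propan-2-ylidene}cyclohexyl]propan-1-ol | OCCC[C@@]1(C)[C@H](CCCO[Si](C)(C)C(C)(C)C)/C(=C(/C)CO[Si](C)(C)C(C)(C)C)CC[C@]1(C)O[Si](CC)(CC)CC | intermediate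
17 | 3-[(1S,2S,5Z,6R)-1,2-dimethyl-2-(triethylsilyloxy)-6-{3-[(tert-butyldimethylsilyl)oxy]propyl}-5-{1-[(tert-butyldimethylsilyl)oxy]propan-2-ylidene}cyclohexyl]propanal | O=CCC[C@@]1(C)[C@H](CCCO[Si](C)(C)C(C)(C)C)/C(=C(/C)CO[Si](C)(C)C(C)(C)C)CC[C@]1(C)O[Si](CC)(CC)CC | intermediate
18 | 2-(triphenyl-λ5-phosphanylidene)propanal | CC(C=O)=P(c1ccccc1)(c1ccccc1)c1ccccc1 | starting material
19 | (2E)-2-methyl-5-[(1S,2S,5Z,6R)-1,2-dimethyl-2-(triethylsilyloxy)-6-{3-[(tert-butyldimethylsilyl)oxy]propyl}-5-{1-[(tert-butyldimethylsilyl)oxy]propan-2-ylidene}cyclohexyl]pent-2-enal | O=C/C(C)=C/CC[C@@]1(C)[C@H](CCCO[Si](C)(C)C(C)(C)C)/C(=C(/C)CO[Si](C)(C)C(C)(C)C)CC[C@]1(C)O[Si](CC)(CC)CC | intermediate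
20 | (S)-citronellal [(3S)-3,7-dimethyloct-6-enal] | O=CC[C@@H](C)CCC=C(C)C | starting material
21 | (3S)-3,7-dimethyloct-6-en-1-yne | C#C[C@@H](C)CCC=C(C)C | intermediate
22 | dicyclohexyl[(1E,3S)-3,7-dimethylocta-1,6-dien-1-yl]borane | B(/C=C/[C@@H](C)CCC=C(C)C)(C1CCCCC1)C1CCCCC1 | intermediate
23 | [(1E,3S)-3,7-dimethylocta-1,6-dien-1-yl](methyl)zinc | C[Zn]/C=C/[C@@H](C)CCC=C(C)C | intermediate
24 | (3E,5R,6E,8S)-1-[(1S,2S,5Z,6R)-1,2-dimethyl-2-(triethylsilyloxy)-6-{3-[(tert-butyldimethylsilyl)oxy]propyl}-5-{1-[(tert-butyldimethylsilyl)oxy]propan-2-ylidene}cyclohexyl]-4,8,12-trimethyltrideca-3,6,11-trien-5-ol | O[C@H](/C=C/[C@@H](C)CCC=C(C)C)/C(C)=C/CC[C@@]1(C)[C@H](CCCO[Si](C)(C)C(C)(C)C)/C(=C(/C)CO[Si](C)(C)C(C)(C)C)CC[C@]1(C)O[Si](CC)(CC)CC | intermediate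
25 | (3E,5R,6E,8S)-1-[(1S,2S,5Z,6R)-1,2-dimethyl-2-(triethylsilyloxy)-6-{3-[(tert-butyldimethylsilyl)oxy]propyl}-5-{1-[(tert-butyldimethylsilyl)oxy]propan-2-ylidene}cyclohexyl]-4,8,12-trimethyltrideca-3,6,11-trien-5-yl acetate | CC(=O)O[C@H](/C=C/[C@@H](C)CCC=C(C)C)/C(C)=C/CC[C@@]1(C)[C@H](CCCO[Si](C)(C)C(C)(C)C)/C(=C(/C)CO[Si](C)(C)C(C)(C)C)CC[C@]1(C)O[Si](CC)(CC)CC | intermediate
26 | (3E,5R,6E,8S)-1-[(1S,2S,5Z,6R)-2-hydroxy-5-(1-hydroxypropan-2-ylidene)-6-(3-hydroxypropyl)-1,2-dimethylcyclohexyl]-4,8,12-trimethyltrideca-3,6,11-trien-5-yl acetate | CC(=O)O[C@H](/C=C/[C@@H](C)CCC=C(C)C)/C(C)=C/CC[C@@]1(C)[C@H](CCCO)/C(=C(/C)CO)CC[C@]1(C)O | intermediate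
27 | (2Z)-2-[(2R,3S,4S)-3-[(3E,5R,6E,8S)-5-acetoxy-4,8,12-trimethyltrideca-3,6,11-trien-1-yl]-4-hydroxy-2-(3-hydroxypropyl)-3,4-dimethylcyclohexylidene]propanal (CNP0259235.1) | CC(=O)O[C@H](/C=C/[C@@H](C)CCC=C(C)C)/C(C)=C/CC[C@@]1(C)[C@H](CCCO)/C(=C(/C)C=O)CC[C@]1(C)O | target

**Total step count:** 16. **Longest linear sequence:** 15 steps (steps 1–11 and 13–16); step 12 is a one-step side branch.

**Three steps most likely to fail**

Step 3. The rod-shaped ynone offers the catalyst little to distinguish the two diene orientations, so enantiofacial discrimination may be poor; the acidic catalyst may also strip the TES dienol ether before cycloaddition. The fallback sets out from 5 and uses an alkene dienophile of the class these catalysts organize best. Cycloaddition of 5 with 2-bromoacrolein under the same type of oxazaborolidinium catalysis should give the bromo aldehyde F1 (formyl trans to the side chain). MeMgBr (THF, −78 °C) should convert it into the bromohydrin F2, and Dess–Martin oxidation into the α-bromo ketone F3. Bromine–copper exchange with Me2CuLi would then generate enolate 8 regiospecifically, and triflation with PhNTf2 returns the route at 9.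

Step 4. Reduction through the minor s-cis enone conformer, or over-reduction of the ketone, would erode the enolate geometry and give an E/Z mixture of triflates. The fallback sets out from 7 and fixes the geometry by mechanism instead of by conformation. Kinetic enolization of the acetyl methyl group (LDA (LiN(iPr)2), then PhNTf2) should give the dienyl triflate F4. Stille coupling with Bu3SnCH2OH (Pd(PPh3)4, LiCl) should give the dienyl alcohol F5. A 1,4-hydrogenation with (η6-naphthalene)Cr(CO)3 and H2 adds hydrogen to both termini of the s-cis-bound diene, so C8 and the new methyl group end up cis on the tetrasubstituted alkene; the route is rejoined at 10.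

Step 8. MeLi may attack the hindered ketone from the wrong face, or enolize it at C9 instead of adding. The fallback sets out from 12 and replaces kinetic addition by a reversible one. Dimethylsulfoxonium methylide (Me3S(O)I, NaH, DMSO) adds reversibly, so the CH2 group should settle equatorial in the chair enforced by the axial C6 chain, giving the spiro-epoxide F6 with oxygen cis to the C11 methyl. LiEt3BH should open it at the CH2 to the tertiary alcohol F7, and TESOTf with 2,6-lutidine returns the route at 14.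

**Further compounds**
F1 | step 3 | 1-bromo-2-{3-[(tert-butyldimethylsilyl)oxy]propyl}-3-methyl-4-(triethylsilyloxy)cyclohex-3-ene-1-carbaldehyde (formyl trans to the side chain) | CC1=C(O[Si](CC)(CC)CC)CC[C@](Br)(C=O)[C@H]1CCCO[Si](C)(C)C(C)(C)C
F2 | step 3 | 1-[1-bromo-2-{3-[(tert-butyldimethylsilyl)oxy]propyl}-3-methyl-4-(triethylsilyloxy)cyclohex-3-en-1-yl]ethan-1-ol (carbinol epimers) | CC1=C(O[Si](CC)(CC)CC)CC[C@](Br)(C(C)O)[C@H]1CCCO[Si](C)(C)C(C)(C)C
F3 | step 3 | 1-[1-bromo-2-{3-[(tert-butyldimethylsilyl)oxy]propyl}-3-methyl-4-(triethylsilyloxy)cyclohex-3-en-1-yl]ethan-1-one | CC1=C(O[Si](CC)(CC)CC)CC[C@](Br)(C(C)=O)[C@H]1CCCO[Si](C)(C)C(C)(C)C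
F4 | step 4 | 1-[6-{3-[(tert-butyldimethylsilyl)oxy]propyl}-5-methyl-4-(triethylsilyloxy)cyclohexa-1,4-dien-1-yl]ethenyl trifluoromethanesulfonate (C6 as in 7) | CC1=C(O[Si](CC)(CC)CC)CC=C(C(=C)OS(=O)(=O)C(F)(F)F)[C@H]1CCCO[Si](C)(C)C(C)(C)C
F5 | step 4 | 2-[6-{3-[(tert-butyldimethylsilyl)oxy]propyl}-5-methyl-4-(triethylsilyloxy)cyclohexa-1,4-dien-1-yl]prop-2-en-1-ol (C6 as in 7) | CC1=C(O[Si](CC)(CC)CC)CC=C(C(=C)CO)[C@H]1CCCO[Si](C)(C)C(C)(C)C
F6 | step 8 | spiro-epoxide of 12 at C10 (1-oxaspiro[2.5]octane; oxygen cis to the C11 methyl) | C=CC[C@@]1(C)[C@H](CCCO[Si](C)(C)C(C)(C)C)/C(=C(/C)CO[Si](C)(C)C(C)(C)C)CC[C@@]12CO2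
F7 | step 8 | (1S,2S,3R,4Z)-1,2-dimethyl-2-(prop-2-en-1-yl)-3-{3-[(tert-butyldimethylsilyl)oxy]propyl}-4-{1-[(tert-butyldimethylsilyl)oxy]propan-2-ylidene}cyclohexan-1-ol | C=CC[C@@]1(C)[C@H](CCCO[Si](C)(C)C(C)(C)C)/C(=C(/C)CO[Si](C)(C)C(C)(C)C)CC[C@]1(C)O
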